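**Retrosynthetic overview**

1. 29 ⇐ 28 (all 22 hydroxy groups carried as methyl or ethyl ethers, freed by BBr3) ⇐ ring D phenol 16 + A–B–B'–C bromide 27 (Ullmann ether bond between ring C C4 and the ring D oxygen).
2. Feature carrying the plan: C1 of each 2,4,6-trioxygenated ring F is bonded to C5 of a pentasubstituted ring E, between the oxygen-bearing C4 and C6, so four ortho oxygens surround every E–F bond. The rings F are therefore grown on ring E: F C1 and C6 are the carbons of an aryl siloxyalkyne, F C2–C5 come from 3-ethoxycyclobutenone 12 (13 ⇐ 11 + 2 × 12).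
3. 11 ⇐ diester 9 (twofold Kowalski homologation) ⇐ ring E phenol 4 (from 1 by formylation and Baeyer–Villiger oxidation) + difluoroaldehyde 5 (double SNAr; the ring D formyl group is then oxidised to the oxygen that later bonds to ring C).
4. 27 ⇐ ring A boronic acid 19 and bromophenol 17 (used once as ring B, once as ring C), joined by Chan–Lam and Ullmann ether syntheses around a ring B aldehyde; the aldehyde becomes a siloxyalkyne and is annulated with 12 to ring B' (the B–B' bond has the same four ortho oxygens).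
5. Ring order: A, B, C, D and both E are bought as benzene rings; both F close together in step 7, B' closes in step 15.

Key step: step 7

Remark: 1, 5, 12, 17 and 19 are taken as purchasable; 13 and the transient 25 hold biaryl axes that are stereogenic while the new ring carries OH and OSi, so they are drawn without axial descriptors and expected as atropisomer mixtures that merge on desilylation; the target has no stereogenic element.

**Route**

Step 1
Reactants: 1 methyl 2,4,6-trimethoxybenzoate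
Product: 2 methyl 3-formyl-2,4,6-trimethoxybenzoate
Conditions: POCl3, DMF, 0 → 70 °C; then H2O
Reagents that add atoms: N,N-dimethylformamide CN(C)C=O; water O
Why: Vilsmeier–Haack formylation can only attack the two equivalent free ring positions, each ortho and para to methoxy groups and meta to the twisted ester, so a single regioisomer is expected.

Step 2
Reactants: 2 methyl 3-formyl-2,4,6-trimethoxybenzoate
Product: 4 methyl 3-hydroxy-2,4,6-trimethoxybenzoate, via aryl formate 3 (not isolated)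
Conditions: mCPBA, CH2Cl2, 0 °C → rt; then K2CO3 (cat.), MeOH, rt
Reagents that add atoms: mCPBA (3-chloroperoxybenzoic acid) O=C(OO)c1cccc(Cl)c1
Why: Baeyer–Villiger (Dakin-type) oxidation of the electron-rich aldehyde between two methoxy groups should proceed by aryl migration to the formate, which catalytic methanolysis cleaves without touching the hindered methyl ester.

Step 3
Reactants: 4 methyl 3-hydroxy-2,4,6-trimethoxybenzoate (2.2 equiv); 5 2,6-difluoro-4-methoxybenzaldehyde
Product: 6 dimethyl 3,3'-[(2-formyl-5-methoxy-1,3-phenylene)bis(oxy)]bis(2,4,6-trimethoxybenzoate)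
Conditions: K2CO3, DMSO, 110 °C
Reagents that add atoms: none
Why: Twofold nucleophilic aromatic substitution (SNAr) in which the ortho formyl group stabilises each Meisenheimer adduct and fluoride leaves, the 4-methoxy group being meta to both reacting carbons.

Step 4
Reactants: 6 dimethyl 3,3'-[(2-formyl-5-methoxy-1,3-phenylene)bis(oxy)]bis(2,4,6-trimethoxybenzoate)
Product: 8 dimethyl 3,3'-[(2-hydroxy-5-methoxy-1,3-phenylene)bis(oxy)]bis(2,4,6-trimethoxybenzoate), via ring D formate 7 (not isolated)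
Conditions: mCPBA, CH2Cl2, rt; then K2CO3 (cat.), MeOH, rt
Reagents that add atoms: mCPBA (3-chloroperoxybenzoic acid) O=C(OO)c1cccc(Cl)c1
Why: Baeyer–Villiger oxidation again favours aryl migration because the migrating ring D carries three oxygen donors, and catalytic methanolysis of the formate should free the phenol while both benzoates stay.

Step 5
Reactants: 8 dimethyl 3,3'-[(2-hydroxy-5-methoxy-1,3-phenylene)bis(oxy)]bis(2,4,6-trimethoxybenzoate)
Product: 9 dimethyl 3,3'-{[2-(benzyloxy)-5-methoxy-1,3-phenylene]bis(oxy)}bis(2,4,6-trimethoxybenzoate)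
Conditions: BnBr, K2CO3, DMF, 60 °C
Reagents that add atoms: benzyl bromide BrCc1ccccc1
Why: Williamson etherification masks the ring D oxygen with a group that should tolerate lithium amides, heat and fluoride and that leaves later by hydrogenolysis.

Step 6
Reactants: 9 dimethyl 3,3'-{[2-(benzyloxy)-5-methoxy-1,3-phenylene]bis(oxy)}bis(2,4,6-trimethoxybenzoate)
Product: 11 2-(benzyloxy)-5-methoxy-1,3-bis{2,4,6-trimethoxy-3-[(triisopropylsiloxy)ethynyl]phenoxy}benzene, via dilithium bis(ynolate) 10 (not isolated)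
Conditions: CH2Br2, LiTMP (lithium 2,2,6,6-tetramethylpiperidide), THF, −78 °C; n-BuLi, −78 → 0 °C; then TIPSCl, −78 °C → rt
Reagents that add atoms: dibromomethane BrCBr; triisopropylsilyl chloride CC(C)[Si](Cl)(C(C)C)C(C)C
Why: Kowalski ester homologation, in which dibromomethyllithium adds to each ester, the dibromo ketone enolate undergoes bromine–lithium exchange and 1,2-aryl shift to the ynolate, and the bulky silyl chloride traps it on oxygen as the siloxyalkyne.

Step 7
Reactants: 11 2-(benzyloxy)-5-methoxy-1,3-bis{2,4,6-trimethoxy-3-[(triisopropylsiloxy)ethynyl]phenoxy}benzene; 12 3-ethoxycyclobut-2-en-1-one (about 4 equiv)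
Product: 13 2-(benzyloxy)-5-methoxy-1,3-bis{3-[4-ethoxy-2-hydroxy-6-(triisopropylsiloxy)phenyl]-2,4,6-trimethoxyphenoxy}benzene
Conditions: toluene, 80 → 110 °C, sealed tube, argon
Reagents that add atoms: none
Why: Danheiser benzannulation run in two directions: thermal four-electron electrocyclic opening of 12 gives an ethoxyvinylketene, which adds in a [2+2] sense across each siloxyalkyne with its carbonyl carbon bonding to the aryl-bearing, nucleophilic alkyne carbon, and the 4-vinylcyclobutenone so formed opens to a dienylketene. Each ring F is then closed by six-electron electrocyclisation between the ketene carbon and the terminal methylene carbon, and tautomerisation gives the phenol. The closest known reaction type is the cyclobutenone–siloxyalkyne benzannulation that gives 2-substituted resorcinol monosilyl ethers. No stereocentre is formed; the two new biaryl axes are stereogenic in 13 (OH against OSi) and an atropisomer mixture is accepted because the axes become symmetric again in 14. The step needs regioselectivity (ring E between OH and OSi, OEt para), which the polarisation of the siloxyalkyne fixes, and reaction of both alkynes, which the excess of 12 and the absence of any metal insertion beside the four ortho oxygens should allow.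

Step 8
Reactants: 13 2-(benzyloxy)-5-methoxy-1,3-bis{3-[4-ethoxy-2-hydroxy-6-(triisopropylsiloxy)phenyl]-2,4,6-trimethoxyphenoxy}benzene
Product: 15 2-(benzyloxy)-5-methoxy-1,3-bis[3-(4-ethoxy-2,6-dimethoxyphenyl)-2,4,6-trimethoxyphenoxy]benzene, via tetraphenol 14 (not isolated)
Conditions: TBAF, THF, 0 °C; then MeI, K2CO3, DMF, 40 °C
Reagents that add atoms: iodomethane CI
Why: Fluoride cleaves the two aryl silyl ethers and Williamson methylation then caps all four ring F oxygens, which removes the axial isomerism and leaves only alkyl ethers beside the benzyl group.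

Step 9
Reactants: 15 2-(benzyloxy)-5-methoxy-1,3-bis[3-(4-ethoxy-2,6-dimethoxyphenyl)-2,4,6-trimethoxyphenoxy]benzene
Product: 16 4-methoxy-2,6-bis[3-(4-ethoxy-2,6-dimethoxyphenyl)-2,4,6-trimethoxyphenoxy]phenol
Conditions: H2 (1 atm), Pd/C, EtOAc–MeOH, rt
Reagents that add atoms: none
Why: Catalytic hydrogenolysis of the single benzyl ether should free the ring D phenol, no other group in 15 being reducible under these conditions.

Step 10
Reactants: 17 4-bromo-2,6-dimethoxyphenol
Product: 18 6-bromo-3-hydroxy-2,4-dimethoxybenzaldehyde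
Conditions: Cl2CHOMe, TiCl4, CH2Cl2, 0 °C → rt; aq HCl work-up
Reagents that add atoms: dichloromethyl methyl ether COC(Cl)Cl; water O
Why: Rieche formylation can only attack the two equivalent free ring positions, each ortho and para to a methoxy group and next to bromine, and hydrolysis on work-up releases the aldehyde.

Step 11
Reactants: 18 6-bromo-3-hydroxy-2,4-dimethoxybenzaldehyde; 19 3,5-dimethoxyphenylboronic acid (2 equiv)
Product: 20 6-bromo-3-(3,5-dimethoxyphenoxy)-2,4-dimethoxybenzaldehyde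
Conditions: Cu(OAc)2, pyridine, 4 Å molecular sieves, CH2Cl2, air, rt
Reagents that add atoms: none
Why: Chan–Lam coupling transfers ring A from boron to the phenol oxygen at room temperature through an aryl copper phenoxide, and the aryl bromide and the aldehyde are inert to it.

Step 12
Reactants: 20 6-bromo-3-(3,5-dimethoxyphenoxy)-2,4-dimethoxybenzaldehyde; 17 4-bromo-2,6-dimethoxyphenol (1.0 equiv)
Product: 21 6-(4-bromo-2,6-dimethoxyphenoxy)-3-(3,5-dimethoxyphenoxy)-2,4-dimethoxybenzaldehyde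
Conditions: CuI (10 mol%), picolinic acid (20 mol%), K3PO4, DMSO, 70 °C, argon
Reagents that add atoms: none
Why: Ullmann ether synthesis in which the ortho formyl group activates the bromide of 20 toward the copper phenoxide well above the electron-rich, unactivated bromide that 17 brings in, so ring C should be attached with its bromine intact.

Step 13
Reactants: 21 6-(4-bromo-2,6-dimethoxyphenoxy)-3-(3,5-dimethoxyphenoxy)-2,4-dimethoxybenzaldehyde
Product: 22 1-(4-bromo-2,6-dimethoxyphenoxy)-4-(3,5-dimethoxyphenoxy)-2-ethynyl-3,5-dimethoxybenzene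
Conditions: dimethyl (1-diazo-2-oxopropyl)phosphonate, K2CO3, MeOH–THF, rt
Reagents that add atoms: dimethyl (1-diazo-2-oxopropyl)phosphonate COP(=O)(OC)C(=[N+]=[N-])C(C)=O
Why: Seyferth–Gilbert homologation with the Ohira–Bestmann reagent converts the aldehyde into the terminal alkyne through a diazoalkene and an alkylidene carbene with 1,2-hydrogen shift, under carbonate conditions that spare the aryl bromide.

Step 14
Reactants: 22 1-(4-bromo-2,6-dimethoxyphenoxy)-4-(3,5-dimethoxyphenoxy)-2-ethynyl-3,5-dimethoxybenzene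
Product: 24 {[2-(4-bromo-2,6-dimethoxyphenoxy)-5-(3,5-dimethoxyphenoxy)-4,6-dimethoxyphenyl]ethynyloxy}triisopropylsilane, via lithium ynolate 23 (not isolated)
Conditions: LiHMDS (LiN(SiMe3)2), THF, −78 °C; t-BuOOLi (from t-BuOOH and LiHMDS), −78 → 0 °C; then TIPSOTf, −78 °C → rt
Reagents that add atoms: tert-butyl hydroperoxide CC(C)(C)OO; triisopropylsilyl trifluoromethanesulfonate CC(C)[Si](OS(=O)(=O)C(F)(F)F)(C(C)C)C(C)C
Why: Ynolate formation by oxidation of the acetylide with lithium tert-butyl peroxide, followed by O-silylation, is a known entry to siloxyalkynes that uses only an amide base, so the aryl bromide should survive.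

Step 15
Reactants: 24 {[2-(4-bromo-2,6-dimethoxyphenoxy)-5-(3,5-dimethoxyphenoxy)-4,6-dimethoxyphenyl]ethynyloxy}triisopropylsilane; 12 3-ethoxycyclobut-2-en-1-one
Product: 26 2-[2-(4-bromo-2,6-dimethoxyphenoxy)-5-(3,5-dimethoxyphenoxy)-4,6-dimethoxyphenyl]-5-ethoxybenzene-1,3-diol, via silyl ether 25 (not isolated)
Conditions: toluene, 80 → 110 °C, sealed tube, argon, slight excess of the cyclobutenone; evaporate; then TBAF, AcOH, THF, 0 °C
Reagents that add atoms: none
Why: Danheiser benzannulation as in step 7 on one siloxyalkyne (vinylketene [2+2] addition, four-electron opening, six-electron closure) should place ring B between OH and OSi of the new ring B' with OEt para, and acetic acid-buffered fluoride desilylation of the crude atropisomer mixture then gives one symmetric resorcinol, the aryl bromide being inert to both the thermal cascade and fluoride.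

Step 16
Reactants: 26 2-[2-(4-bromo-2,6-dimethoxyphenoxy)-5-(3,5-dimethoxyphenoxy)-4,6-dimethoxyphenyl]-5-ethoxybenzene-1,3-diol
Product: 27 2-(4-bromo-2,6-dimethoxyphenoxy)-5-(3,5-dimethoxyphenoxy)-4'-ethoxy-2',4,6,6'-tetramethoxy-1,1'-biphenyl
Conditions: MeI, K2CO3, DMF, 40 °C
Reagents that add atoms: iodomethane CI
Why: Williamson methylation of the two ring B' phenols turns ring B' into a 4-ethoxy-2,6-dimethoxyphenyl group and leaves the aryl bromide as the only reactive site.

Step 17
Reactants: 16 4-methoxy-2,6-bis[3-(4-ethoxy-2,6-dimethoxyphenyl)-2,4,6-trimethoxyphenoxy]phenol; 27 2-(4-bromo-2,6-dimethoxyphenoxy)-5-(3,5-dimethoxyphenoxy)-4'-ethoxy-2',4,6,6'-tetramethoxy-1,1'-biphenyl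
Product: 28 nonadeca-O-methyl tri-O-ethyl ether of the target (ring F and ring B' para oxygens as OEt, all other oxygens as OMe)
Conditions: CuI (20 mol%), picolinic acid (40 mol%), K3PO4, DMSO, 110 °C, argon
Reagents that add atoms: none
Why: Ullmann diaryl ether synthesis with CuI and picolinic acid, a ligand system suited to phenols with two ortho substituents, should join the ring D phenoxide to the unhindered ring C bromide, these being the only phenol and the only halide present.

Step 18
Reactants: 28 nonadeca-O-methyl tri-O-ethyl ether of the target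
Product: 29 CNP0117322.0 (target)
Conditions: BBr3 (excess), CH2Cl2, −78 °C → rt; then MeOH, H2O; handled under argon
Reagents that add atoms: none
Why: BBr3 ether cleavage proceeds by bromide attack on the O-alkyl carbon of each borane adduct, whereas diaryl ethers and biaryl bonds offer no such carbon, so all twenty-two hydroxy groups should be freed with the skeleton intact.

**Compound list**

1 | methyl 2,4,6-trimethoxybenzoate | COC(=O)c1c(OC)cc(OC)cc1OC | starting material
2 | methyl 3-formyl-2,4,6-trimethoxybenzoate | COC(=O)c1c(OC)cc(OC)c(C=O)c1OC | intermediate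
3 | methyl 3-(formyloxy)-2,4,6-trimethoxybenzoate | COC(=O)c1c(OC)cc(OC)c(OC=O)c1OC | intermediate
4 | methyl 3-hydroxy-2,4,6-trimethoxybenzoate (ring E phenol) | COC(=O)c1c(OC)cc(OC)c(O)c1OC | intermediate
5 | 2,6-difluoro-4-methoxybenzaldehyde | COc1cc(F)c(C=O)c(F)c1 | starting material
6 | dimethyl 3,3'-[(2-formyl-5-methoxy-1,3-phenylene)bis(oxy)]bis(2,4,6-trimethoxybenzoate) | COc1cc(Oc2c(OC)cc(OC)c(C(=O)OC)c2OC)c(C=O)c(Oc2c(OC)cc(OC)c(C(=O)OC)c2OC)c1 | intermediate
7 | dimethyl 3,3'-{[2-(formyloxy)-5-methoxy-1,3-phenylene]bis(oxy)}bis(2,4,6-trimethoxybenzoate) | COc1cc(Oc2c(OC)cc(OC)c(C(=O)OC)c2OC)c(OC=O)c(Oc2c(OC)cc(OC)c(C(=O)OC)c2OC)c1 | intermediate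
8 | dimethyl 3,3'-[(2-hydroxy-5-methoxy-1,3-phenylene)bis(oxy)]bis(2,4,6-trimethoxybenzoate) | COc1cc(Oc2c(OC)cc(OC)c(C(=O)OC)c2OC)c(O)c(Oc2c(OC)cc(OC)c(C(=O)OC)c2OC)c1 | intermediate
9 | dimethyl 3,3'-{[2-(benzyloxy)-5-methoxy-1,3-phenylene]bis(oxy)}bis(2,4,6-trimethoxybenzoate) | COc1cc(Oc2c(OC)cc(OC)c(C(=O)OC)c2OC)c(OCc2ccccc2)c(Oc2c(OC)cc(OC)c(C(=O)OC)c2OC)c1 | intermediate
10 | dilithium bis(ynolate) of the ring D bis(ether) | [Li+].[Li+].COc1cc(Oc2c(OC)cc(OC)c(C#C[O-])c2OC)c(OCc2ccccc2)c(Oc2c(OC)cc(OC)c(C#C[O-])c2OC)c1 | intermediate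
11 | 2-(benzyloxy)-5-methoxy-1,3-bis{2,4,6-trimethoxy-3-[(triisopropylsiloxy)ethynyl]phenoxy}benzene | COc1cc(Oc2c(OC)cc(OC)c(C#CO[Si](C(C)C)(C(C)C)C(C)C)c2OC)c(OCc2ccccc2)c(Oc2c(OC)cc(OC)c(C#CO[Si](C(C)C)(C(C)C)C(C)C)c2OC)c1 | intermediate
12 | 3-ethoxycyclobut-2-en-1-one | CCOC1=CC(=O)C1 | starting material
13 | 2-(benzyloxy)-5-methoxy-1,3-bis{3-[4-ethoxy-2-hydroxy-6-(triisopropylsiloxy)phenyl]-2,4,6-trimethoxyphenoxy}benzene | COc1cc(Oc2c(OC)cc(OC)c(-c3c(O)cc(OCC)cc3O[Si](C(C)C)(C(C)C)C(C)C)c2OC)c(OCc2ccccc2)c(Oc2c(OC)cc(OC)c(-c3c(O)cc(OCC)cc3O[Si](C(C)C)(C(C)C)C(C)C)c2OC)c1 | intermediate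
14 | 2-(benzyloxy)-5-methoxy-1,3-bis[3-(4-ethoxy-2,6-dihydroxyphenyl)-2,4,6-trimethoxyphenoxy]benzene | COc1cc(Oc2c(OC)cc(OC)c(-c3c(O)cc(OCC)cc3O)c2OC)c(OCc2ccccc2)c(Oc2c(OC)cc(OC)c(-c3c(O)cc(OCC)cc3O)c2OC)c1 | intermediate
15 | 2-(benzyloxy)-5-methoxy-1,3-bis[3-(4-ethoxy-2,6-dimethoxyphenyl)-2,4,6-trimethoxyphenoxy]benzene | COc1cc(Oc2c(OC)cc(OC)c(-c3c(OC)cc(OCC)cc3OC)c2OC)c(OCc2ccccc2)c(Oc2c(OC)cc(OC)c(-c3c(OC)cc(OCC)cc3OC)c2OC)c1 | intermediate
16 | 4-methoxy-2,6-bis[3-(4-ethoxy-2,6-dimethoxyphenyl)-2,4,6-trimethoxyphenoxy]phenol | COc1cc(Oc2c(OC)cc(OC)c(-c3c(OC)cc(OCC)cc3OC)c2OC)c(O)c(Oc2c(OC)cc(OC)c(-c3c(OC)cc(OCC)cc3OC)c2OC)c1 | intermediate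
17 | 4-bromo-2,6-dimethoxyphenol | COc1cc(Br)cc(OC)c1O | starting material
18 | 6-bromo-3-hydroxy-2,4-dimethoxybenzaldehyde | O=Cc1c(OC)c(O)c(OC)cc1Br | intermediate
19 | 3,5-dimethoxyphenylboronic acid | COc1cc(OC)cc(B(O)O)c1 | starting material
20 | 6-bromo-3-(3,5-dimethoxyphenoxy)-2,4-dimethoxybenzaldehyde | O=Cc1c(OC)c(Oc2cc(OC)cc(OC)c2)c(OC)cc1Br | intermediate
21 | 6-(4-bromo-2,6-dimethoxyphenoxy)-3-(3,5-dimethoxyphenoxy)-2,4-dimethoxybenzaldehyde | O=Cc1c(OC)c(Oc2cc(OC)cc(OC)c2)c(OC)cc1Oc1c(OC)cc(Br)cc1OC | intermediate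
22 | 1-(4-bromo-2,6-dimethoxyphenoxy)-4-(3,5-dimethoxyphenoxy)-2-ethynyl-3,5-dimethoxybenzene | C#Cc1c(OC)c(Oc2cc(OC)cc(OC)c2)c(OC)cc1Oc1c(OC)cc(Br)cc1OC | intermediate
23 | lithium 2-[2-(4-bromo-2,6-dimethoxyphenoxy)-5-(3,5-dimethoxyphenoxy)-4,6-dimethoxyphenyl]ethynolate | [Li+].[O-]C#Cc1c(OC)c(Oc2cc(OC)cc(OC)c2)c(OC)cc1Oc1c(OC)cc(Br)cc1OC | intermediate
24 | {[2-(4-bromo-2,6-dimethoxyphenoxy)-5-(3,5-dimethoxyphenoxy)-4,6-dimethoxyphenyl]ethynyloxy}triisopropylsilane | CC(C)[Si](OC#Cc1c(OC)c(Oc2cc(OC)cc(OC)c2)c(OC)cc1Oc1c(OC)cc(Br)cc1OC)(C(C)C)C(C)C | intermediate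
25 | 2-[2-(4-bromo-2,6-dimethoxyphenoxy)-5-(3,5-dimethoxyphenoxy)-4,6-dimethoxyphenyl]-5-ethoxy-3-(triisopropylsiloxy)phenol | CCOc1cc(O)c(-c2c(OC)c(Oc3cc(OC)cc(OC)c3)c(OC)cc2Oc2c(OC)cc(Br)cc2OC)c(O[Si](C(C)C)(C(C)C)C(C)C)c1 | intermediate
26 | 2-[2-(4-bromo-2,6-dimethoxyphenoxy)-5-(3,5-dimethoxyphenoxy)-4,6-dimethoxyphenyl]-5-ethoxybenzene-1,3-diol | CCOc1cc(O)c(-c2c(OC)c(Oc3cc(OC)cc(OC)c3)c(OC)cc2Oc2c(OC)cc(Br)cc2OC)c(O)c1 | intermediate
27 | 2-(4-bromo-2,6-dimethoxyphenoxy)-5-(3,5-dimethoxyphenoxy)-4'-ethoxy-2',4,6,6'-tetramethoxy-1,1'-biphenyl (A–B–B'–C bromide) | CCOc1cc(OC)c(-c2c(OC)c(Oc3cc(OC)cc(OC)c3)c(OC)cc2Oc2c(OC)cc(Br)cc2OC)c(OC)c1 | intermediate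
28 | nonadeca-O-methyl tri-O-ethyl ether of the target | COc1cc(OC)cc(Oc2c(OC)cc(Oc3c(OC)cc(Oc4c(Oc5c(OC)cc(OC)c(-c6c(OC)cc(OCC)cc6OC)c5OC)cc(OC)cc4Oc4c(OC)cc(OC)c(-c5c(OC)cc(OCC)cc5OC)c4OC)cc3OC)c(-c3c(OC)cc(OCC)cc3OC)c2OC)c1 | intermediate
29 | CNP0117322.0 | Oc1cc(O)cc(Oc2c(O)cc(Oc3c(O)cc(Oc4c(Oc5c(O)cc(O)c(-c6c(O)cc(O)cc6O)c5O)cc(O)cc4Oc4c(O)cc(O)c(-c5c(O)cc(O)cc5O)c4O)cc3O)c(-c3c(O)cc(O)cc3O)c2O)c1 | target

**Step count and risks**

Total step count: 18. Longest linear sequence: 11 steps (steps 1–9, then 17 and 18); the branch to 27 is 7 steps (steps 10–16).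

Steps most likely to fail:

Step 7 (the benzannulation in step 15 shares this risk). Cyclobutenone 12 is stabilised as a vinylogous ester and may open slowly. The temperature then needed could let the siloxyalkynes rearrange to silylketenes or leave the second alkyne unreacted, and excess ketene may acylate the new phenols. The fallback sets out from 11 and generates the same ethoxyvinylketene at room temperature by photochemical Wolff rearrangement: 11 would be irradiated (about 300 nm, 1,2-dichloroethane) with 1-diazo-3-ethoxybut-3-en-2-one F1, made by diazo transfer to the corresponding methyl ketone. Brief warming to 80 °C should then complete ring opening and electrocyclisation, and the route is rejoined at 13.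

Step 6. Dibromomethyllithium is thermally labile, and its addition to an ester carbonyl shielded by two ortho methoxy groups may be slower than its decay. The excess n-BuLi may also deprotonate the benzyl ether or ring positions between two ether oxygens. The fallback sets out from 9 and avoids both the carbenoid and the alkyllithium. LiAlH4 reduction should give diol F2 and MnO2 oxidation dialdehyde F3. Ohira–Bestmann homologation (as in step 13) should give dialkyne F4. Acetylide oxidation with t-BuOOLi and TIPSOTf trapping (as in step 14) then rejoins the route at 11.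

Step 17. Carbon–oxygen bond formation at a phenoxide oxygen flanked by two large aryloxy groups may be slow, so that hydrodebromination of 27 outruns coupling. The fallback sets out from 27 and changes the coupling mode from halide to boron. Miyaura borylation (B2pin2, Pd(dppf)Cl2, KOAc, dioxane) should give pinacol boronate F5, and NaIO4/NH4OAc cleavage boronic acid F6. Chan–Lam coupling of F6 with 16 (Cu(OAc)2, pyridine, molecular sieves, air, rt) rejoins the route at 28.

**Further compounds**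

F1 | step 7 | 1-diazo-3-ethoxybut-3-en-2-one | C=C(OCC)C(=O)C=[N+]=[N-]
F2 | step 6 | 2-(benzyloxy)-5-methoxy-1,3-bis[3-(hydroxymethyl)-2,4,6-trimethoxyphenoxy]benzene | COc1cc(Oc2c(OC)cc(OC)c(CO)c2OC)c(OCc2ccccc2)c(Oc2c(OC)cc(OC)c(CO)c2OC)c1
F3 | step 6 | 2-(benzyloxy)-5-methoxy-1,3-bis(3-formyl-2,4,6-trimethoxyphenoxy)benzene | COc1cc(Oc2c(OC)cc(OC)c(C=O)c2OC)c(OCc2ccccc2)c(Oc2c(OC)cc(OC)c(C=O)c2OC)c1
F4 | step 6 | 2-(benzyloxy)-5-methoxy-1,3-bis(3-ethynyl-2,4,6-trimethoxyphenoxy)benzene | COc1cc(Oc2c(OC)cc(OC)c(C#C)c2OC)c(OCc2ccccc2)c(Oc2c(OC)cc(OC)c(C#C)c2OC)c1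
F5 | step 17 | pinacol boronate of 27 (Bpin in place of Br on ring C) | CCOc1cc(OC)c(-c2c(OC)c(Oc3cc(OC)cc(OC)c3)c(OC)cc2Oc2c(OC)cc(B3OC(C)(C)C(C)(C)O3)cc2OC)c(OC)c1
F6 | step 17 | boronic acid of 27 (B(OH)2 in place of Br on ring C) | CCOc1cc(OC)c(-c2c(OC)c(Oc3cc(OC)cc(OC)c3)c(OC)cc2Oc2c(OC)cc(B(O)O)cc2OC)c(OC)c1
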